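**Retrosynthetic overview**

1. The target is reached from a bis-silylated benzofuran-4-ol by O-methylation at C4' and cleavage of both aryl silyl ethers.
2. The strategy rests on the benzofuran carbocycle (C3a', C4', C5', C6', C7', C7a'), a 2-methylphloroglucinol ring whose three oxygens are all different (C4'-OMe, C6'-OH, furan oxygen on C7a') with the methyl at C5'. This ring is cut at C4'–C5', C6'–C7' and C3a'–C4' into a 2-aryl-5-(diazoacetyl)furan and 1-(triisopropylsilyloxy)propyne; the benzannulation returns C4'-OH free and C6'-O silylated, so no selective protection is needed.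
3. The flavan–furan bond C8–C2' comes from a Suzuki coupling of an 8-bromoflavan with 5-(methoxycarbonyl)furan-2-boronic acid; the ester is then converted into the diazoketone.
4. The flavan (rings A and C, phenyl ring B, C2 stereocentre) is taken from (2S)-alpinetin by O-silylation, C4 deoxygenation and C8 bromination.
5. Ring order: the flavan rings and the furan are bought; the only ring made is the benzene ring of the benzofuran, closed onto the furan in step 9.

Key step: step 9

Assumption: commercial alpinetin is taken to be the natural (2S)-enantiomer of high enantiomeric purity; C2 is the only stereocentre of the target, is never touched, and its optical purity is to be checked by chiral HPLC at flavan 4.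

**Route**

Step 1
Reactants: 1 (2S)-alpinetin [(2S)-7-hydroxy-5-methoxyflavanone]
Product: 2 (2S)-5-methoxy-7-(triisopropylsilyloxy)flavanone
Conditions: TIPSCl, imidazole, DMF, 0 → 25 °C
Reagents that add atoms: triisopropylsilyl chloride, CC(C)[Si](Cl)(C(C)C)C(C)C
Why: Silylation of the only hydroxyl (an acidic, vinylogous-acid phenol) with a weak amine base, which should not open the flavanone by retro-oxa-Michael reaction, so C2 keeps its configuration.

Step 2
Reactants: 2 (2S)-5-methoxy-7-(triisopropylsilyloxy)flavanone
Product: 3 (2S)-5-methoxy-7-(triisopropylsilyloxy)flavan-4-ol (mixture of C4 epimers, used as such)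
Conditions: NaBH4, THF/MeOH, 0 °C
Reagents that add atoms: none
Why: Borohydride reduction of the aryl ketone; the new C4 carbinol centre (expected mainly 2,4-cis from axial hydride delivery) does not matter because step 3 removes it, and the aryl silyl ether should tolerate the short exposure at 0 °C.

Step 3
Reactants: 3 (2S)-5-methoxy-7-(triisopropylsilyloxy)flavan-4-ol
Product: 4 (2S)-5-methoxy-7-(triisopropylsilyloxy)flavan
Conditions: Et3SiH (6 equiv), CF3CO2H, CH2Cl2, −20 → 0 °C
Reagents that add atoms: none
Why: Ionic hydrogenation, in which acid ionises the C4 alcohol to a benzylic cation stabilised by O1, the 5-methoxy and the 7-silyloxy groups and excess silane reduces it; C2 carries only an unsubstituted phenyl, so its C–O bond should not ionise and the configuration is retained.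

Step 4
Reactants: 4 (2S)-5-methoxy-7-(triisopropylsilyloxy)flavan
Product: 5 (2S)-8-bromo-5-methoxy-7-(triisopropylsilyloxy)flavan
Conditions: NBS (1.0 equiv), CH2Cl2, −78 → 0 °C, dark
Reagents that add atoms: N-bromosuccinimide, O=C1CCC(=O)N1Br
Why: Electrophilic aromatic bromination of the phloroglucinol-type ring A, which in 5,7-di-O-protected flavans is known to go to C8 (flanked by the ring oxygen) rather than to C6 (flanked by two exocyclic alkoxy/silyloxy groups); one equivalent at low temperature should avoid dibromination and benzylic attack.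

Step 5
Reactants: 5 (2S)-8-bromo-5-methoxy-7-(triisopropylsilyloxy)flavan; 6 5-(methoxycarbonyl)furan-2-boronic acid (1.5–2 equiv)
Product: 7 methyl 5-[(2S)-5-methoxy-7-(triisopropylsilyloxy)flavan-8-yl]furan-2-carboxylate
Conditions: Pd(OAc)2 (5 mol %), SPhos (10 mol %), K3PO4, THF/H2O, 40 °C
Reagents that add atoms: none
Why: Suzuki–Miyaura coupling in which the bulky, electron-rich biarylphosphine should allow oxidative addition into the hindered C8–Br bond at a temperature low enough to limit protodeboronation of the 2-furylboronic acid, while the methyl ester and the silyl ether tolerate aqueous phosphate.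

Step 6
Reactants: 7 methyl 5-[(2S)-5-methoxy-7-(triisopropylsilyloxy)flavan-8-yl]furan-2-carboxylate
Product: 9 5-[(2S)-5-methoxy-7-(triisopropylsilyloxy)flavan-8-yl]furan-2-carboxylic acid, via trimethylstannyl ester 8 (not isolated)
Conditions: Me3SnOH, ClCH2CH2Cl, 80 °C; then 0.1 M HCl wash
Reagents that add atoms: trimethyltin hydroxide, C[Sn](C)(C)O
Why: Tin hydroxide-mediated cleavage of the methyl ester under essentially neutral conditions, chosen because aqueous alkali could attack the aryl silyl ether; the acid wash frees the acid from its tin carboxylate.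

Step 7
Reactants: 9 5-[(2S)-5-methoxy-7-(triisopropylsilyloxy)flavan-8-yl]furan-2-carboxylic acid
Product: 11 (2S)-8-[5-(diazoacetyl)furan-2-yl]-5-methoxy-7-(triisopropylsilyloxy)flavan, via acid chloride 10 (not isolated)
Conditions: (COCl)2, cat. DMF, CH2Cl2, 0 → 25 °C; evaporate; CH2N2 (excess), Et2O/THF, 0 °C
Reagents that add atoms: diazomethane, C=[N+]=[N-] (oxalyl chloride, O=C(Cl)C(=O)Cl, supplies chlorine to intermediate 10 only)
Why: Acid chloride formation followed by C-acylation of diazomethane (first stage of the Arndt–Eistert sequence); excess diazomethane takes up the HCl, and the molecule has no free hydroxyl that diazomethane could methylate.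

Step 8
Reactants: 12 propyne
Product: 15 triisopropyl(prop-1-yn-1-yloxy)silane, via 1-propynyllithium 13 (not isolated), via lithium prop-1-yn-1-olate 14 (not isolated)
Conditions: n-BuLi, THF, −78 °C; add to LiOOt-Bu [t-BuOOH + LiN(SiMe3)2, THF, −78 °C], −78 → 0 °C; then TIPSOTf, −78 → 0 °C
Reagents that add atoms: tert-butyl hydroperoxide (as its lithium salt), CC(C)(C)OO; triisopropylsilyl trifluoromethanesulfonate, CC(C)[Si](C(C)C)(C(C)C)OS(=O)(=O)C(F)(F)F
Why: Oxidation of a lithium acetylide by lithium tert-butyl peroxide (attack of the acetylide on the peroxide O–O bond with loss of tert-butoxide) gives the ynolate, which the bulky silyl triflate should capture on oxygen to give the siloxyalkyne.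

Step 9
Reactants: 11 (2S)-8-[5-(diazoacetyl)furan-2-yl]-5-methoxy-7-(triisopropylsilyloxy)flavan; 15 triisopropyl(prop-1-yn-1-yloxy)silane (2.5 equiv)
Product: 20 (2S)-8-[4-hydroxy-5-methyl-6-(triisopropylsilyloxy)benzofuran-2-yl]-5-methoxy-7-(triisopropylsilyloxy)flavan, via furylketene 16 (not isolated), via siloxycyclobutenone 17 (not isolated), via dienylketene 18 (not isolated), via cyclohexadienone tautomer 19 (not isolated)
Conditions: hν (300 nm, Pyrex), degassed ClCH2CH2Cl, 25 °C; then 80 °C
Reagents that add atoms: none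
Why: Light expels N2 from 11 and the furyl group migrates to the carbene carbon (Wolff rearrangement) to give furylketene 16, whose carbonyl carbon bonds to the nucleophilic, methyl-bearing carbon of ynol ether 15 and whose α-carbon bonds to the oxygen-bearing carbon in a [2+2] cycloaddition (C4'–C5' and C6'–C7'), giving cyclobutenone 17. On heating, reversible four-electron electrocyclic opening of 17 gives dienylketene 18, whose third π bond is the furan C4=C5 bond; six-electron electrocyclization joins the ketene carbon to furan C4 (bond C3a'–C4'), which closes the six-membered carbocycle of the benzofuran onto the furan, and enolization of dienone 19 gives phenol 20. The closest known reaction type is the Danheiser benzannulation in its photochemical diazoketone form, established for aryl and heteroaryl diazoketones with siloxyalkynes. No lasting stereocentre is formed (C4 of 17 and C3a' of 19 disappear on ring opening and aromatization), and the neutral, non-ionising conditions leave the benzylic ether centre C2 alone. The regiochemistry needed is secured twice by the substrate: the polarization of the siloxyalkyne places methyl at C5' and silyloxy at C6', and the ring closure can only reach furan C4 because furan C5 carries the ketene chain and C2 the flavan. The cascade therefore delivers a free C4' hydroxyl beside a silylated C6' oxygen without any selective protection.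

Step 10
Reactants: 20 (2S)-8-[4-hydroxy-5-methyl-6-(triisopropylsilyloxy)benzofuran-2-yl]-5-methoxy-7-(triisopropylsilyloxy)flavan
Product: 21 (2S)-5-methoxy-8-[4-methoxy-5-methyl-6-(triisopropylsilyloxy)benzofuran-2-yl]-7-(triisopropylsilyloxy)flavan
Conditions: MeI, K2CO3, acetone, 40 °C
Reagents that add atoms: iodomethane, CI
Why: Williamson O-methylation of the only free phenol (C4'-OH); aryl triisopropylsilyl ethers should withstand K2CO3 in acetone, so the C6' and C7 oxygens stay masked.

Step 11
Reactants: 21 (2S)-5-methoxy-8-[4-methoxy-5-methyl-6-(triisopropylsilyloxy)benzofuran-2-yl]-7-(triisopropylsilyloxy)flavan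
Product: 22 (2S)-8-(6-hydroxy-4-methoxy-5-methylbenzofuran-2-yl)-5-methoxyflavan-7-ol (CNP0000229.1)
Conditions: Bu4NF, AcOH, THF, 0 °C
Reagents that add atoms: none
Why: Fluoride-induced cleavage of both aryl silyl ethers, driven by Si–F bond formation; acetic acid buffering keeps the electron-rich phenols protonated, and no stereocentre is involved.

**Compound list**

1 | (2S)-alpinetin, (2S)-7-hydroxy-5-methoxyflavanone | COc1cc(O)cc2c1C(=O)C[C@@H](c1ccccc1)O2 | starting material
2 | (2S)-5-methoxy-7-(triisopropylsilyloxy)flavanone | COc1cc(O[Si](C(C)C)(C(C)C)C(C)C)cc2c1C(=O)C[C@@H](c1ccccc1)O2 | intermediate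
3 | (2S)-5-methoxy-7-(triisopropylsilyloxy)flavan-4-ol (C4 epimers) | COc1cc(O[Si](C(C)C)(C(C)C)C(C)C)cc2c1C(O)C[C@@H](c1ccccc1)O2 | intermediate
4 | (2S)-5-methoxy-7-(triisopropylsilyloxy)flavan | COc1cc(O[Si](C(C)C)(C(C)C)C(C)C)cc2c1CC[C@@H](c1ccccc1)O2 | intermediate
5 | (2S)-8-bromo-5-methoxy-7-(triisopropylsilyloxy)flavan | COc1cc(O[Si](C(C)C)(C(C)C)C(C)C)c(Br)c2c1CC[C@@H](c1ccccc1)O2 | intermediate
6 | 5-(methoxycarbonyl)furan-2-boronic acid | COC(=O)c1ccc(B(O)O)o1 | starting material
7 | methyl 5-[(2S)-5-methoxy-7-(triisopropylsilyloxy)flavan-8-yl]furan-2-carboxylate | COc1cc(O[Si](C(C)C)(C(C)C)C(C)C)c(-c3ccc(C(=O)OC)o3)c2c1CC[C@@H](c1ccccc1)O2 | intermediate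
8 | trimethylstannyl 5-[(2S)-5-methoxy-7-(triisopropylsilyloxy)flavan-8-yl]furan-2-carboxylate | COc1cc(O[Si](C(C)C)(C(C)C)C(C)C)c(-c3ccc(C(=O)O[Sn](C)(C)C)o3)c2c1CC[C@@H](c1ccccc1)O2 | intermediate (not isolated)
9 | 5-[(2S)-5-methoxy-7-(triisopropylsilyloxy)flavan-8-yl]furan-2-carboxylic acid | COc1cc(O[Si](C(C)C)(C(C)C)C(C)C)c(-c3ccc(C(=O)O)o3)c2c1CC[C@@H](c1ccccc1)O2 | intermediate
10 | 5-[(2S)-5-methoxy-7-(triisopropylsilyloxy)flavan-8-yl]furan-2-carbonyl chloride | COc1cc(O[Si](C(C)C)(C(C)C)C(C)C)c(-c3ccc(C(=O)Cl)o3)c2c1CC[C@@H](c1ccccc1)O2 | intermediate (not isolated)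
11 | (2S)-8-[5-(diazoacetyl)furan-2-yl]-5-methoxy-7-(triisopropylsilyloxy)flavan | COc1cc(O[Si](C(C)C)(C(C)C)C(C)C)c(-c3ccc(C(=O)C=[N+]=[N-])o3)c2c1CC[C@@H](c1ccccc1)O2 | intermediate (key-step precursor)
12 | propyne | CC#C | starting material
13 | 1-propynyllithium | CC#C[Li] | intermediate (not isolated)
14 | lithium prop-1-yn-1-olate | [Li+].CC#C[O-] | intermediate (not isolated)
15 | triisopropyl(prop-1-yn-1-yloxy)silane | CC#CO[Si](C(C)C)(C(C)C)C(C)C | intermediate (key-step partner)
16 | (2S)-5-methoxy-8-[5-(2-oxoethenyl)furan-2-yl]-7-(triisopropylsilyloxy)flavan (furylketene) | COc1cc(O[Si](C(C)C)(C(C)C)C(C)C)c(-c3ccc(C=C=O)o3)c2c1CC[C@@H](c1ccccc1)O2 | intermediate (not isolated)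
17 | 4-{5-[(2S)-5-methoxy-7-(triisopropylsilyloxy)flavan-8-yl]furan-2-yl}-2-methyl-3-(triisopropylsilyloxy)cyclobut-2-en-1-one (ring CH epimers) | COc1cc(O[Si](C(C)C)(C(C)C)C(C)C)c(-c3ccc(C4C(=O)C(C)=C4O[Si](C(C)C)(C(C)C)C(C)C)o3)c2c1CC[C@@H](c1ccccc1)O2 | intermediate (not isolated)
18 | 4-{5-[(2S)-5-methoxy-7-(triisopropylsilyloxy)flavan-8-yl]furan-2-yl}-2-methyl-3-(triisopropylsilyloxy)buta-1,3-dien-1-one (dienylketene, furyl cis to the ketene-bearing carbon) | COc1cc(O[Si](C(C)C)(C(C)C)C(C)C)c(-c3ccc(/C=C(\C(C)=C=O)O[Si](C(C)C)(C(C)C)C(C)C)o3)c2c1CC[C@@H](c1ccccc1)O2 | intermediate (not isolated)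
19 | 2-[(2S)-5-methoxy-7-(triisopropylsilyloxy)flavan-8-yl]-5-methyl-6-(triisopropylsilyloxy)-3aH-benzofuran-4-one (C3a' epimers) | COc1cc(O[Si](C(C)C)(C(C)C)C(C)C)c(C3=CC4C(=O)C(C)=C(O[Si](C(C)C)(C(C)C)C(C)C)C=C4O3)c2c1CC[C@@H](c1ccccc1)O2 | intermediate (not isolated)
20 | (2S)-8-[4-hydroxy-5-methyl-6-(triisopropylsilyloxy)benzofuran-2-yl]-5-methoxy-7-(triisopropylsilyloxy)flavan | COc1cc(O[Si](C(C)C)(C(C)C)C(C)C)c(-c3cc4c(O)c(C)c(O[Si](C(C)C)(C(C)C)C(C)C)cc4o3)c2c1CC[C@@H](c1ccccc1)O2 | intermediate (key-step product)
21 | (2S)-5-methoxy-8-[4-methoxy-5-methyl-6-(triisopropylsilyloxy)benzofuran-2-yl]-7-(triisopropylsilyloxy)flavan | COc1cc(O[Si](C(C)C)(C(C)C)C(C)C)c(-c3cc4c(OC)c(C)c(O[Si](C(C)C)(C(C)C)C(C)C)cc4o3)c2c1CC[C@@H](c1ccccc1)O2 | intermediate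
22 | (2S)-8-(6-hydroxy-4-methoxy-5-methylbenzofuran-2-yl)-5-methoxyflavan-7-ol | COc1cc(O)c(-c2cc3c(OC)c(C)c(O)cc3o2)c2c1CC[C@@H](c1ccccc1)O2 | target

**Step count**

Total: 11 steps. Longest linear sequence: 10 steps (steps 1–7 and 9–11 from alpinetin); the siloxyalkyne branch is one step (step 8).

**Steps most likely to fail, with fallbacks**

Step 9 (key step). The arylfuran chromophore of the substrate and the arylbenzofuran chromophore of the product may compete for light and undergo secondary photoreactions. The phenolic product may also capture ketene intermediates as aryl esters, and the thermal stage may stall at the cyclobutenone. The fallback makes the same ketene in the dark by a different reaction and sets out from diazoketone 11. A PhCO2Ag/Et3N-catalysed Wolff rearrangement in aqueous THF (Arndt–Eistert homologation) should give {5-[(2S)-5-methoxy-7-(triisopropylsilyloxy)flavan-8-yl]furan-2-yl}acetic acid F1. Oxalyl chloride with catalytic DMF converts it into {5-[(2S)-5-methoxy-7-(triisopropylsilyloxy)flavan-8-yl]furan-2-yl}acetyl chloride F2. Slow addition of Et3N to F2 and siloxyalkyne 15 in toluene at 0–25 °C generates furylketene 16 by dehydrochlorination, and the ketene is trapped by [2+2] cycloaddition. The fallback comes back to the route at cyclobutenone 17, which is heated at 80–110 °C to give 20 by the same ring opening and electrocyclization.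

Step 5. Protodeboronation of the electron-poor 2-furylboronic acid may outrun oxidative addition and transmetalation with the hindered, electron-rich bromide, and some ester hydrolysis may occur. The fallback replaces the boron nucleophile by an organozinc and sets out from bromide 5. LiCl-promoted insertion of zinc dust into commercial methyl 5-bromofuran-2-carboxylate (COC(=O)c1ccc(Br)o1) in THF at 25 °C should give [5-(methoxycarbonyl)furan-2-yl]zinc bromide F3. Negishi coupling of F3 with 5 (Pd(OAc)2, SPhos, THF, 50 °C, no base, no water) comes back to the route at ester 7.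

Step 3. In acid the C4 cation may attack the electron-rich ring A of a second molecule (flavan C4-to-C8 or C4-to-C6 oligomerisation), and the silyl ether may be partly lost. The fallback avoids the cation altogether and sets out from flavanone 2, bypassing alcohol 3. Condensation with TsNHNH2 (EtOH, 60 °C) should give (2S)-5-methoxy-7-(triisopropylsilyloxy)flavanone 4-tosylhydrazone F4. Reduction with catecholborane (CHCl3, 0 °C) and then NaOAc·3H2O at reflux (tosylhydrazone reduction through the diazene, with loss of N2 and sulfinate) comes back to the route at flavan 4.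

**Further compounds**

F1 | step 9 | {5-[(2S)-5-methoxy-7-(triisopropylsilyloxy)flavan-8-yl]furan-2-yl}acetic acid | COc1cc(O[Si](C(C)C)(C(C)C)C(C)C)c(-c3ccc(CC(=O)O)o3)c2c1CC[C@@H](c1ccccc1)O2
F2 | step 9 | {5-[(2S)-5-methoxy-7-(triisopropylsilyloxy)flavan-8-yl]furan-2-yl}acetyl chloride | COc1cc(O[Si](C(C)C)(C(C)C)C(C)C)c(-c3ccc(CC(=O)Cl)o3)c2c1CC[C@@H](c1ccccc1)O2
F3 | step 5 | [5-(methoxycarbonyl)furan-2-yl]zinc bromide | COC(=O)c1ccc([Zn]Br)o1
F4 | step 3 | (2S)-5-methoxy-7-(triisopropylsilyloxy)flavanone 4-tosylhydrazone | COc1cc(O[Si](C(C)C)(C(C)C)C(C)C)cc2c1C(=NNS(=O)(=O)c1ccc(C)cc1)C[C@@H](c1ccccc1)O2
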